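- The ratio of charge lost to charge made into target, read at each run's ceiling, is what we follow from flask to flask.

| flask | starting material | remark | time |
|---|---|---|---|
| epsilon | 9 mM | run made earlier |  |
| delta | 29 mM | run made earlier |  |
| gamma | 110 mM | run made earlier |  |
| cedar | 100 mM |  | 12 h |
| elm | 20 mM |  | 12 h |
| alder | 32 mM |  | 12 h |
| ash | 50 mM |  | 12 h |
| maple | 8.0 mM |  | 12 h |

- epsilon (time / h: target / %): 0.833: 16; 2.00: 47; 4.00: 68; 6.00: 79; 8.00: 83
- delta (time / h: target / %): 0.833: 16; 2.00: 39; 4.00: 53; 6.00: 62; 8.00: 64
- gamma (time / h: target / %): 0.667: 7; 1.33: 15; 2.50: 26; 4.00: 32; 8.00: 40

(scatter of a reading: 1.5 percentage points)

1. the flasks by amount of target, in percent of the starting material charged, highest first, at 12 h (cedar / elm / alder / ash / maple)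
2. the amount of target, in percent of the starting material charged of the flask you put first, at 12 h
3. the amount of target, in percent of the starting material charged of the flask you put last, at 12 h

- In the epsilon run, the last two rises over 2.00 h read as shrinking by a factor 0.364. If the delta run's tail shrinks by the same factor, its last readings put the delta ceiling near 65.1% of the charge, an estimate that carries the scatter of those readings, with a lost-to-target ratio of 0.535.
- We take a first-order route against a second-order loss of starting material. Integrating the two rates puts the ceiling at 69.3% where they tie at the start, a ratio of 0.443, and this tie is our zero of the scale.
- Scaling the delta ratio down to the tie, the crossover charge, at which both routes use starting material equally fast at the start, is 24.0 mM.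
- If the ratio grows in proportion to the charge, cedar ends at 35.1%, and the flasks rank from the smallest charge up.
- Proportion is the weak link: it gives the gamma run 33.0%, less than the 41.2% its tail suggests.
- The integrated law replaces it: with u the charge over the crossover charge, the ceiling is the natural logarithm of one plus u, divided by u. For the gamma run it gives 37.5%, still under the tail estimate but nearer to it than the proportional figure. We therefore commit to 86.3% for maple and 39.4% for cedar.
- The forecast gives 87% for maple and 45% for cedar, and it orders the flasks maple > elm > alder > ash > cedar on the ground that “Both the rate and the ceiling fall with concentration”. Its order matches ours, but its cedar value is higher than ours.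
- The flasks give maple > elm > alder > ash > cedar, with maple at 86.2% and cedar at 39.5%, so the forecast's cedar value stands 5.5 percentage points too high.

    starting material ⇌ intermediate A (K = 40.4, k = 2.10 /h)
    starting material ⇌ intermediate B (K = 0.110, k = 0.791 /h)
    intermediate A → target (k = 0.532 /h)
    2 starting material → self-condensation product (k = 46.0 /M/h)

- In maple at the start, the forward step from starting material to intermediate A uses starting material 2.9 times as fast as self-condensation does (the selectivity factor, forward rate alone), and our crossover charge, a value read from the runs, is 3.00 times maple's charge. At 12 h, in percent of the charge with each self-condensation product counted as two starting material, maple holds 86.2% target and 13.6% self-condensation product, and cedar holds 39.5% and 60.4%. For the neighbour flask, maple with 14 mM of starting material, the integrated law with our crossover charge gives 78.8%, and that flask ends with 78.7% target.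

The readings were generated by integration on assumed constants; noise was put on by code.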